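A direct plan would build ring C first: silylated vanillin and the 1‑ethoxy‑3,4‑bis(silyloxy)diene A1 would be joined by a catalytic asymmetric hetero‑Diels–Alder reaction to the 2‑aryl‑3‑silyloxy‑2,3‑dihydropyran‑4‑one A2.
A2 would be sulfenylated and oxidised to the 5‑sulfinyl derivative A3, and ring A would be annulated last by a Diels–Alder reaction with the prenylated vinylketene acetal A4, followed by sulfoxide elimination and aromatisation.
Its weakest points would be:
(a) The run‑up to A1: two protections, a Weinreb amide, a vinyllithium addition, an enone isomerisation and an enol silylation would be spent on a four‑carbon diene, many steps for little gain in complexity.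
(b) The setting of C3: the cycloaddition would be expected to give the cis isomer, so C3 would be left to an acid equilibration next to the ketone, with C2 at risk through ring opening.
(c) The ring‑A annulation: a cycloaddition not yet shown for a sulfinyl dihydropyranone would have to be run on the enantioenriched late intermediate A3, with its regiochemistry and the thermal survival of the sulfoxide unproven.

Plan of the new route
The retrosynthesis cuts C3–O (oxidation of the C3=C4 enol ether), then the C2–C1′ bond between rings C and B (conjugate arylation of a chromone), then C8–prenyl (traced back to an O5 prenyl ether by a Claisen–Cope shift), then O1–C2 and C2–C3 of the pyranone (C2 from a formamide acetal).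
Ring A is bought with its three oxygens, ring C is annulated on it as a flat, achiral 4‑pyranone, and ring B is attached last.
The key step rests on the vinylogous ester O1–C2=C3–C4=O: C2 is its β‑carbon and ring B is its only substituent outside the bicycle, so ring B can arrive as an aryl nucleophile under catalyst control while ring C is dearomatised.
O5 and C8 stand para on ring A, so a prenyl group parked on O5 leaves O1 as the only free hydroxyl for ring closure and later lands on C8.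
No diene has to be prepared, C3 is set by attack anti to the 2‑aryl group (kinetic and thermodynamic preference agree), and ring A is never built, so no untested annulation falls on late chiral material.

Key step: step 7

Assumption: the sense of induction of the palladium–pyridinooxazoline catalyst is taken to be the same for the substituted chromone as for chromone itself, which makes the (R)‑ligand the one that gives 2S; the (S)‑ligand would be used if a trial addition showed otherwise.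

Step 1
Reactants: 1 2′,6′‑dihydroxy‑4′‑methoxyacetophenone; 2 prenyl bromide (1‑bromo‑3‑methylbut‑2‑ene)
Product: 3 1‑[2‑hydroxy‑4‑methoxy‑6‑(3‑methylbut‑2‑enyloxy)phenyl]ethanone
Conditions: 2 (1.05 equiv), K2CO3, acetone, 56 °C
Reagents that add atoms: none
Why: Williamson ether synthesis should stop after one alkylation because the two hydroxyls of 1 are equivalent and the one left in 3 is held in a hydrogen bond to the acetyl group; this tells the future O5 (ether) and O1 (free hydroxyl) apart.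

Step 2
Reactants: 3 1‑[2‑hydroxy‑4‑methoxy‑6‑(3‑methylbut‑2‑enyloxy)phenyl]ethanone
Product: 5 7‑methoxy‑5‑(3‑methylbut‑2‑enyloxy)‑4H‑chromen‑4‑one, via enaminone 4 (not isolated)
Conditions: Me2NCH(OMe)2, toluene, 95 °C; then AcOH, 70 °C
Reagents that add atoms: N,N‑dimethylformamide dimethyl acetal, COC(OC)N(C)C
Why: Condensation at the acetyl methyl group and acid‑promoted addition–elimination by the only free phenol (enaminone route to chromones) close ring C through O1–C2 without a regiochemical choice, and acetic acid is too weak to cleave the prenyl ether.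

Step 3
Reactants: 5 7‑methoxy‑5‑(3‑methylbut‑2‑enyloxy)‑4H‑chromen‑4‑one
Product: 8 5‑hydroxy‑7‑methoxy‑8‑(3‑methylbut‑2‑enyl)‑4H‑chromen‑4‑one, via C6‑substituted dienone 6 (not isolated), via C8‑substituted dienone 7 (not isolated)
Conditions: Eu(fod)3 [Eu(C10H10F7O2)3] (10 mol %), NaHCO3, PhCl, 85 °C
Reagents that add atoms: none
Why: The europium chelate of O5 and the C4 carbonyl should accelerate a para‑Claisen (Claisen–Cope) rearrangement in which the prenyl group moves from O5 to C6 with allyl inversion (6) and on to C8 with a second inversion (7), enolisation then giving the 5‑hydroxy‑8‑prenyl pattern, as is documented for 5‑prenyloxy flavones and flavanones.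

Step 4
Reactants: 8 5‑hydroxy‑7‑methoxy‑8‑(3‑methylbut‑2‑enyl)‑4H‑chromen‑4‑one
Product: 9 5‑(tert‑butyldimethylsilyloxy)‑7‑methoxy‑8‑(3‑methylbut‑2‑enyl)‑4H‑chromen‑4‑one
Conditions: TBSOTf, 2,6‑lutidine, CH2Cl2, 0 °C → rt
Reagents that add atoms: tert‑butyldimethylsilyl triflate, CC(C)(C)[Si](C)(C)OS(=O)(=O)C(F)(F)F
Why: Silyl ether protection with the silyl triflate overcomes the hydrogen bond of the 5‑hydroxyl and masks the acidic 4‑keto‑5‑hydroxy chelate, which could otherwise bind the palladium catalyst of step 7.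

Step 5
Reactants: 10 4‑bromo‑2‑methoxyphenol
Product: 11 (4‑bromo‑2‑methoxyphenoxy)(tert‑butyl)dimethylsilane
Conditions: TBSCl, imidazole, CH2Cl2, rt
Reagents that add atoms: tert‑butyldimethylsilyl chloride, CC(C)(C)[Si](C)(C)Cl
Why: Imidazole‑promoted silyl ether protection of an unhindered phenol is routine and gives a group that the final fluoride treatment removes.

Step 6
Reactants: 11 (4‑bromo‑2‑methoxyphenoxy)(tert‑butyl)dimethylsilane
Product: 14 [4‑(tert‑butyldimethylsilyloxy)‑3‑methoxyphenyl]boronic acid, via aryllithium 12 (not isolated), via lithium triisopropoxyborate 13 (not isolated)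
Conditions: n‑BuLi, THF, −78 °C; B(OiPr)3, −78 °C → rt; aq. NH4Cl
Reagents that add atoms: triisopropyl borate, CC(C)OB(OC(C)C)OC(C)C; water, O
Why: Bromine–lithium exchange and borylation of the aryllithium, followed by mild hydrolysis, give the boronic acid, the aryl silyl ether being stable to n‑BuLi at −78 °C and to aqueous NH4Cl.

Step 7
Reactants: 9 5‑(tert‑butyldimethylsilyloxy)‑7‑methoxy‑8‑(3‑methylbut‑2‑enyl)‑4H‑chromen‑4‑one; 14 [4‑(tert‑butyldimethylsilyloxy)‑3‑methoxyphenyl]boronic acid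
Product: 15 (2S)‑5‑(tert‑butyldimethylsilyloxy)‑2‑[4‑(tert‑butyldimethylsilyloxy)‑3‑methoxyphenyl]‑7‑methoxy‑8‑(3‑methylbut‑2‑enyl)chroman‑4‑one
Conditions: Pd(OCOCF3)2 (5 mol %), (R)‑t‑BuPyOx [(R)‑4‑tert‑butyl‑2‑(pyridin‑2‑yl)‑4,5‑dihydrooxazole] (6 mol %), 14 (2 equiv), H2O (5 equiv), ClCH2CH2Cl, 60 °C
Reagents that add atoms: none
Why: The cationic divalent palladium complex of the pyridinooxazoline takes up the aryl group of 14 by transmetalation, the C2=C3 bond of 9 inserts into the Pd–aryl bond so that C2–C1′ is formed, and the C3‑bound palladium enolate is protonated by water, which returns the hydroxo complex (asymmetric conjugate addition, here a dearomatising 1,4‑arylation of the 4‑pyranone). The closest known reaction type is the addition of arylboronic acids to chromones under Pd(OCOCF3)2 and t‑BuPyOx, which gives flavanones in high enantiomeric excess, and 9 differs from those substrates only in its ring‑A substituents. No ring is closed; the flat ring C becomes the saturated ring that carries C2. C2 is set by the ligand, whose tert‑butyl group lets only one enantioface of the coordinated C2=C3 bond insert, the (R)‑ligand being chosen for 2S. The step needs 1,4‑selectivity (the carbonyl is a vinylogous ester and arylpalladium species do not add 1,2), chemoselectivity over the prenyl group (an unactivated trisubstituted alkene does not insert) and protonation instead of β‑hydride elimination to the flavone (secured by water and the absence of an oxidant). The neutral, base‑free medium should keep the flavanone from racemising through retro‑oxa‑Michael ring opening.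

Step 8
Reactants: 15 (2S)‑5‑(tert‑butyldimethylsilyloxy)‑2‑[4‑(tert‑butyldimethylsilyloxy)‑3‑methoxyphenyl]‑7‑methoxy‑8‑(3‑methylbut‑2‑enyl)chroman‑4‑one
Product: 16 (2S)‑5‑(tert‑butyldimethylsilyloxy)‑2‑[4‑(tert‑butyldimethylsilyloxy)‑3‑methoxyphenyl]‑7‑methoxy‑8‑(3‑methylbut‑2‑enyl)‑4‑(trimethylsilyloxy)‑2H‑chromene
Conditions: TMSOTf, Et3N, CH2Cl2, 0 °C; non‑aqueous work‑up, used crude
Reagents that add atoms: trimethylsilyl triflate, C[Si](C)(C)OS(=O)(=O)C(F)(F)F
Why: Soft enolisation with silyl triflate and amine (silyl enol ether formation) can occur only toward C3 and avoids a free enolate, which could expel the O1 phenoxide and erase C2.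

Step 9
Reactants: 16 (2S)‑5‑(tert‑butyldimethylsilyloxy)‑2‑[4‑(tert‑butyldimethylsilyloxy)‑3‑methoxyphenyl]‑7‑methoxy‑8‑(3‑methylbut‑2‑enyl)‑4‑(trimethylsilyloxy)‑2H‑chromene
Product: 19 (2R,3R)‑3,5‑dihydroxy‑2‑(4‑hydroxy‑3‑methoxyphenyl)‑7‑methoxy‑8‑(3‑methylbut‑2‑enyl)chroman‑4‑one (CNP0195184.1), via silyloxy epoxide 17 (not isolated), via 3‑silyloxy ketone 18 (not isolated)
Conditions: DMDO (1.0 equiv), acetone/CH2Cl2, −78 °C; volatiles removed cold; then HF·pyridine, pyridine (excess), THF, 0 °C → rt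
Reagents that add atoms: dimethyldioxirane, CC1(C)OO1
Why: In this Rubottom oxidation the dioxirane should epoxidise the electron‑rich silyl enol ether much faster than the isolated prenyl alkene and from the face opposite to the 2‑aryl group, so that C3–O forms trans to the aryl group (3R), which is also the more stable diequatorial arrangement; silyl migration gives 18, and buffered fluoride then removes the three silyl groups without base (silyl ether cleavage).

Compound list
1 | 2′,6′‑dihydroxy‑4′‑methoxyacetophenone | CC(=O)c1c(O)cc(OC)cc1O | starting material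
2 | prenyl bromide (1‑bromo‑3‑methylbut‑2‑ene) | CC(C)=CCBr | starting material
3 | 1‑[2‑hydroxy‑4‑methoxy‑6‑(3‑methylbut‑2‑enyloxy)phenyl]ethanone | CC(=O)c1c(O)cc(OC)cc1OCC=C(C)C | intermediate
4 | (E)‑3‑(dimethylamino)‑1‑[2‑hydroxy‑4‑methoxy‑6‑(3‑methylbut‑2‑enyloxy)phenyl]prop‑2‑en‑1‑one (not isolated) | CN(C)/C=C/C(=O)c1c(O)cc(OC)cc1OCC=C(C)C | intermediate
5 | 7‑methoxy‑5‑(3‑methylbut‑2‑enyloxy)‑4H‑chromen‑4‑one | O=c1ccoc2cc(OC)cc(OCC=C(C)C)c12 | intermediate
6 | 7‑methoxy‑6‑(2‑methylbut‑3‑en‑2‑yl)‑6H‑chromene‑4,5‑dione, racemic at C6 (not isolated) | O=C1C=COC2=C1C(=O)C(C(C)(C)C=C)C(OC)=C2 | intermediate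
7 | 7‑methoxy‑8‑(3‑methylbut‑2‑enyl)‑8H‑chromene‑4,5‑dione, racemic at C8 (not isolated) | O=C1C=COC2=C1C(=O)C=C(OC)C2CC=C(C)C | intermediate
8 | 5‑hydroxy‑7‑methoxy‑8‑(3‑methylbut‑2‑enyl)‑4H‑chromen‑4‑one | O=c1ccoc2c(CC=C(C)C)c(OC)cc(O)c12 | intermediate
9 | 5‑(tert‑butyldimethylsilyloxy)‑7‑methoxy‑8‑(3‑methylbut‑2‑enyl)‑4H‑chromen‑4‑one | O=c1ccoc2c(CC=C(C)C)c(OC)cc(O[Si](C)(C)C(C)(C)C)c12 | intermediate
10 | 4‑bromo‑2‑methoxyphenol | COc1cc(Br)ccc1O | starting material
11 | (4‑bromo‑2‑methoxyphenoxy)(tert‑butyl)dimethylsilane | COc1cc(Br)ccc1O[Si](C)(C)C(C)(C)C | intermediate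
12 | [4‑(tert‑butyldimethylsilyloxy)‑3‑methoxyphenyl]lithium (not isolated) | COc1cc([Li])ccc1O[Si](C)(C)C(C)(C)C | intermediate
13 | lithium [4‑(tert‑butyldimethylsilyloxy)‑3‑methoxyphenyl]tri(propan‑2‑yloxy)borate (not isolated) | COc1cc([B-](OC(C)C)(OC(C)C)OC(C)C)ccc1O[Si](C)(C)C(C)(C)C.[Li+] | intermediate
14 | [4‑(tert‑butyldimethylsilyloxy)‑3‑methoxyphenyl]boronic acid | COc1cc(B(O)O)ccc1O[Si](C)(C)C(C)(C)C | intermediate
15 | (2S)‑5‑(tert‑butyldimethylsilyloxy)‑2‑[4‑(tert‑butyldimethylsilyloxy)‑3‑methoxyphenyl]‑7‑methoxy‑8‑(3‑methylbut‑2‑enyl)chroman‑4‑one | COc1cc([C@H]2Oc3c(CC=C(C)C)c(OC)cc(O[Si](C)(C)C(C)(C)C)c3C(=O)C2)ccc1O[Si](C)(C)C(C)(C)C | intermediate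
16 | (2S)‑5‑(tert‑butyldimethylsilyloxy)‑2‑[4‑(tert‑butyldimethylsilyloxy)‑3‑methoxyphenyl]‑7‑methoxy‑8‑(3‑methylbut‑2‑enyl)‑4‑(trimethylsilyloxy)‑2H‑chromene | COc1cc([C@H]2Oc3c(CC=C(C)C)c(OC)cc(O[Si](C)(C)C(C)(C)C)c3C(O[Si](C)(C)C)=C2)ccc1O[Si](C)(C)C(C)(C)C | intermediate
17 | 3,4‑epoxide of 16: 5‑(tert‑butyldimethylsilyloxy)‑2‑[4‑(tert‑butyldimethylsilyloxy)‑3‑methoxyphenyl]‑3,4‑epoxy‑7‑methoxy‑8‑(3‑methylbut‑2‑enyl)‑4‑(trimethylsilyloxy)chroman, oxirane oxygen on the face opposite to the 2‑aryl group (not isolated) | COc1cc([C@H]2Oc3c(CC=C(C)C)c(OC)cc(O[Si](C)(C)C(C)(C)C)c3[C@]4(O[Si](C)(C)C)O[C@H]24)ccc1O[Si](C)(C)C(C)(C)C | intermediate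
18 | (2R,3R)‑5‑(tert‑butyldimethylsilyloxy)‑2‑[4‑(tert‑butyldimethylsilyloxy)‑3‑methoxyphenyl]‑7‑methoxy‑8‑(3‑methylbut‑2‑enyl)‑3‑(trimethylsilyloxy)chroman‑4‑one (not isolated) | COc1cc([C@H]2Oc3c(CC=C(C)C)c(OC)cc(O[Si](C)(C)C(C)(C)C)c3C(=O)[C@@H]2O[Si](C)(C)C)ccc1O[Si](C)(C)C(C)(C)C | intermediate
19 | (2R,3R)‑3,5‑dihydroxy‑2‑(4‑hydroxy‑3‑methoxyphenyl)‑7‑methoxy‑8‑(3‑methylbut‑2‑enyl)chroman‑4‑one | COc1cc([C@H]2Oc3c(CC=C(C)C)c(OC)cc(O)c3C(=O)[C@@H]2O)ccc1O | target

Total step count: 9. Longest linear sequence: 7 (steps 1, 2, 3, 4, 7, 8, 9); steps 5 and 6 form the side branch.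

Steps most likely to fail

Step 7. The insertion into the electron‑rich, peri‑substituted chromone may be slow, so that protodeboronation of the boronic acid outruns the addition, or the facial selectivity may be insufficient. Partial loss of the 5‑silyl group would do no harm, since step 8 would silylate O5 again. The fallback sets out from chromone 9 and aryllithium 12 and gives up catalyst control in favour of a resolution. Aryllithium 12 (2 equiv) and CuI would give the lithium bis[4‑(tert‑butyldimethylsilyloxy)‑3‑methoxyphenyl]cuprate F1. With TMSCl in THF at −78 °C, F1 should add to 9 to give the racemic silyl enol ether F2, which aqueous NH4Cl would hydrolyse to the racemic flavanone F3. Kinetic resolution by asymmetric transfer hydrogenation (RhCl[(R,R)‑TsDPEN](C5Me5), HCO2H/Et3N, EtOAc, rt, stopped near half conversion) should then reduce the 2R enantiomer to the cis‑(2R,4R)‑flavan‑4‑ol F4 and leave the 2S ketone. The catalyst enantiomer is the one that reduces the 2R ketone faster, expected to be the (R,R)‑complex. The route is rejoined at 15.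

Step 3. Dienone 6 may enolise before the second shift, which would leave the allyl unit on C6 as a 1,1‑dimethylallyl group, or the prenyl ether may be cleaved by the Lewis acid. The fallback sets out from acetophenone 1 and places the prenyl group by cross‑coupling instead of rearrangement. Me2NCH(OMe)2 would give the enaminone (E)‑1‑(2,6‑dihydroxy‑4‑methoxyphenyl)‑3‑(dimethylamino)prop‑2‑en‑1‑one F5, and AcOH would close it to 5‑hydroxy‑7‑methoxy‑4H‑chromen‑4‑one F6; either hydroxyl gives the same chromone. TBSOTf and 2,6‑lutidine would give 5‑(tert‑butyldimethylsilyloxy)‑7‑methoxy‑4H‑chromen‑4‑one F7. Iodination with N‑iodosuccinimide in MeCN should go to C8, which is para to O5, while C6 is shielded by the silyl ether, and give 5‑(tert‑butyldimethylsilyloxy)‑8‑iodo‑7‑methoxy‑4H‑chromen‑4‑one F8. Stille coupling of F8 with tributyl(3‑methylbut‑2‑enyl)stannane and Pd(PPh3)4 in DMF at 90 °C would give the linear prenyl arene. The route is rejoined at 9.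

Step 9. The dioxirane may also epoxidise the prenyl double bond, or the enol ether may hydrolyse before it is oxidised. The fallback sets out from flavanone 15 and uses an oxidant that does not attack unactivated alkenes. KN(SiMe3)2 in THF at −78 °C would give the potassium enolate F9, kept cold to hold back ring opening. 2‑(Phenylsulfonyl)‑3‑phenyloxaziridine should hydroxylate F9 anti to the 2‑aryl group to give (2R,3R)‑5‑(tert‑butyldimethylsilyloxy)‑2‑[4‑(tert‑butyldimethylsilyloxy)‑3‑methoxyphenyl]‑3‑hydroxy‑7‑methoxy‑8‑(3‑methylbut‑2‑enyl)chroman‑4‑one F10. HF·pyridine in pyridine/THF would then remove both silyl groups. The route is rejoined at 19.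

Further compounds
F1 | step 7 | lithium bis[4‑(tert‑butyldimethylsilyloxy)‑3‑methoxyphenyl]cuprate | [Li+].COc1cc([Cu-]c2ccc(O[Si](C)(C)C(C)(C)C)c(OC)c2)ccc1O[Si](C)(C)C(C)(C)C
F2 | step 7 | racemic 5‑(tert‑butyldimethylsilyloxy)‑2‑[4‑(tert‑butyldimethylsilyloxy)‑3‑methoxyphenyl]‑7‑methoxy‑8‑(3‑methylbut‑2‑enyl)‑4‑(trimethylsilyloxy)‑2H‑chromene | COc1cc(C2Oc3c(CC=C(C)C)c(OC)cc(O[Si](C)(C)C(C)(C)C)c3C(O[Si](C)(C)C)=C2)ccc1O[Si](C)(C)C(C)(C)C
F3 | step 7 | racemic 5‑(tert‑butyldimethylsilyloxy)‑2‑[4‑(tert‑butyldimethylsilyloxy)‑3‑methoxyphenyl]‑7‑methoxy‑8‑(3‑methylbut‑2‑enyl)chroman‑4‑one | COc1cc(C2Oc3c(CC=C(C)C)c(OC)cc(O[Si](C)(C)C(C)(C)C)c3C(=O)C2)ccc1O[Si](C)(C)C(C)(C)C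
F4 | step 7 | (2R,4R)‑5‑(tert‑butyldimethylsilyloxy)‑2‑[4‑(tert‑butyldimethylsilyloxy)‑3‑methoxyphenyl]‑7‑methoxy‑8‑(3‑methylbut‑2‑enyl)chroman‑4‑ol | COc1cc([C@@H]2Oc3c(CC=C(C)C)c(OC)cc(O[Si](C)(C)C(C)(C)C)c3[C@H](O)C2)ccc1O[Si](C)(C)C(C)(C)C
F5 | step 3 | (E)‑1‑(2,6‑dihydroxy‑4‑methoxyphenyl)‑3‑(dimethylamino)prop‑2‑en‑1‑one | CN(C)/C=C/C(=O)c1c(O)cc(OC)cc1O
F6 | step 3 | 5‑hydroxy‑7‑methoxy‑4H‑chromen‑4‑one | O=c1ccoc2cc(OC)cc(O)c12
F7 | step 3 | 5‑(tert‑butyldimethylsilyloxy)‑7‑methoxy‑4H‑chromen‑4‑one | O=c1ccoc2cc(OC)cc(O[Si](C)(C)C(C)(C)C)c12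
F8 | step 3 | 5‑(tert‑butyldimethylsilyloxy)‑8‑iodo‑7‑methoxy‑4H‑chromen‑4‑one | O=c1ccoc2c(I)c(OC)cc(O[Si](C)(C)C(C)(C)C)c12
F9 | step 9 | potassium enolate of 15, potassium (2S)‑5‑(tert‑butyldimethylsilyloxy)‑2‑[4‑(tert‑butyldimethylsilyloxy)‑3‑methoxyphenyl]‑7‑methoxy‑8‑(3‑methylbut‑2‑enyl)‑2H‑chromen‑4‑olate | COc1cc([C@H]2Oc3c(CC=C(C)C)c(OC)cc(O[Si](C)(C)C(C)(C)C)c3C([O-])=C2)ccc1O[Si](C)(C)C(C)(C)C.[K+]
F10 | step 9 | (2R,3R)‑5‑(tert‑butyldimethylsilyloxy)‑2‑[4‑(tert‑butyldimethylsilyloxy)‑3‑methoxyphenyl]‑3‑hydroxy‑7‑methoxy‑8‑(3‑methylbut‑2‑enyl)chroman‑4‑one | COc1cc([C@H]2Oc3c(CC=C(C)C)c(OC)cc(O[Si](C)(C)C(C)(C)C)c3C(=O)[C@@H]2O)ccc1O[Si](C)(C)C(C)(C)C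
A1 | direct plan | (1E,3Z)‑4‑(tert‑butyldimethylsilyloxy)‑1‑ethoxy‑3‑(trimethylsilyloxy)buta‑1,3‑diene | CCO/C=C/C(O[Si](C)(C)C)=C/O[Si](C)(C)C(C)(C)C
A2 | direct plan | (2R,3R)‑3‑(tert‑butyldimethylsilyloxy)‑2‑[4‑(tert‑butyldimethylsilyloxy)‑3‑methoxyphenyl]‑2,3‑dihydro‑4H‑pyran‑4‑one | COc1cc([C@H]2OC=CC(=O)[C@@H]2O[Si](C)(C)C(C)(C)C)ccc1O[Si](C)(C)C(C)(C)C
A3 | direct plan | (2R,3R)‑3‑(tert‑butyldimethylsilyloxy)‑2‑[4‑(tert‑butyldimethylsilyloxy)‑3‑methoxyphenyl]‑5‑(phenylsulfinyl)‑2,3‑dihydro‑4H‑pyran‑4‑one | COc1cc([C@H]2OC=C(S(=O)c3ccccc3)C(=O)[C@@H]2O[Si](C)(C)C(C)(C)C)ccc1O[Si](C)(C)C(C)(C)C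
A4 | direct plan | (3Z)‑1,3‑dimethoxy‑7‑methyl‑1‑(trimethylsilyloxy)octa‑1,3,6‑triene | COC(O[Si](C)(C)C)=C/C(OC)=C/CC=C(C)C
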